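The readings are simulated from invented constants; scatter was added.

The north run cannot be one first-order loss at a steady constant. Write S for the starting material left, and L for the natural logarithm of the charge over S. In the north run L climbed at 0.152 min⁻¹ up to 1.2 min, but at 0.0587 min⁻¹ from 5.2 min to 11 min, which is slower.

| flask | starting material | free catalyst | time |
|---|---|---|---|
| north | 0.120 M | 0.00960 M |  |
| north-west | 0.0480 M | 0.00960 M |  |
| west | 0.120 M | 0.00480 M |  |
| north-east | 0.120 M | 0.00150 M | 11 min |

| run | time / min | [target] / M |
|---|---|---|
| north run | 0.39 | 0.0078 |
| north run | 1.2 | 0.0200 |
| north run | 2.3 | 0.0316 |
| north run | 3.6 | 0.0398 |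
| north run | 5.2 | 0.0483 |
| north run | 6.9 | 0.0548 |
| north run | 8.9 | 0.0632 |
| north run | 11 | 0.0690 |
| north-west run | 0.39 | 0.0035 |
| north-west run | 1.2 | 0.0081 |
| north-west run | 2.3 | 0.0137 |
| north-west run | 3.6 | 0.0162 |
| north-west run | 5.2 | 0.0202 |
| north-west run | 6.9 | 0.0236 |
| north-west run | 8.9 | 0.0247 |
| north-west run | 11 | 0.0277 |
| west run | 0.39 | 0.0047 |
| west run | 1.2 | 0.0144 |
| west run | 2.3 | 0.0235 |
| west run | 3.6 | 0.0309 |
| west run | 5.2 | 0.0384 |
| west run | 6.9 | 0.0451 |
| west run | 8.9 | 0.0546 |
| west run | 11 | 0.0614 |

(each reading ± 6 × 10⁻⁴ M)

- the power of [starting material] that the first rate follows, about the charge of the north run; measure it at two percent of starting material made into target (one fixed amount of target, the same in the runs compared)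
- the power of [free catalyst] that the first rate follows, about the charge of the north run; measure it at two percent of starting material made into target
- the north-west run starts with 0.0720 M less of starting material than the north run, and with no target. Compared where both hold the same amount of starting material, once fifteen percent of what the north-west run was charged with has turned into target, is the north-west run faster, slower or alike (within a tenth)?
- target in the north-east run at 11 min, as a share of the starting material charged

- Overall: starting material -> target, with free catalyst as catalyst.
- Constant volume, constant temperature.
- An order is taken over about fifteen percent of the charge, up and down.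

So I kept a ledger for the limiting reagent, the starting material. Each mole lost appears as target, so S is the charge minus the target read. I split L into two entries. The first is a steady entry that grows with time. Over the same late window, the west run gave 0.0571 min⁻¹ and the north-west run 0.0542 min⁻¹. Charges of catalyst and starting material differed, yet the slopes stayed close. Their mean with the north run is 0.0567 min⁻¹, the background constant, the late climb of L per minute.

The second entry is the catalyst's credit, the part of L above the steady entry. At 11 min the north run held a credit of 0.232, and the west run 0.0933. That is a ratio of 2.49 for a catalyst ratio of 2.00, so I scaled the credit roughly with the catalyst charged.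

For the north-east run the credit became 0.0363. The steady entry over 11 min was 0.624. The books closed at L = 0.660, which is 48.3% of the charge as target.

The same ledger served the comparison. By 1.2 min the north-west run had turned 16.9%, past the asked point, with L climbing at 0.154 min⁻¹. The north run still held 0.0510 M at its last reading, more than the north-west charge, so I took the late constant for it. I called the north-west run faster, by a factor of 2.72.

The forecast differed from me on the yield, giving 34% (range 24% to 43%), with orders 0.97 and 0.7 and the answer faster, and it held that “the catalyst loses activity with time”.

The simulation gave orders 1.1 and 0.73, the answer faster, and 46.3% in the north-east run, a little below my figure.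

    free catalyst + starting material → target + free catalyst (13.98 M⁻¹ min⁻¹)
    free catalyst → spent catalyst (0.5040 min⁻¹)
    starting material → target (0.05274 min⁻¹)

The north-east run shows where its target comes from. The background constant of 0.0567 min⁻¹, acting over 11 min, turns 46.4% of the north-east charge into target. Without the uncatalysed conversion of starting material into target, that run ends at 4.06% instead of 46.3%.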